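**Plan**
- Retrosynthetic cuts, in order: (a) the ester C–O bond, which releases angelic acid. (b) The aryl–CH2 bond of the 4-benzyl arm, whose CH2 is raised to a lactol/lactone carbon tied to the oxygen of the C3–CH2O arm. (c) O1–C2 and C4–C5 of the oxolane in one stroke, which removes O1–C5H2 as formaldehyde and leaves C2–C3–C4 as a cyclopropane. (d) The cyclopropane, back to a (Z)-cinnamyl diazoacetate.
- Enabling feature: C2 is benzylic to an electron-rich 3,4-dimethoxyphenyl ring (donor). C4 carries a carbon that can stand at the carbonyl level (acceptor). The C3–CH2O and C4–CH2 arms are cis, so both fit into a temporary gamma-lactone ring fused to the cyclopropane (6-aryl-3-oxabicyclo[3.1.0]hexan-2-one).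
- Forward order: the aryl–C3 chain is joined and reduced to the Z-alkene. Cyclopropane and lactone rings then close together from the diazoacetate. A formal (3+2) cycloaddition with formaldehyde builds the oxolane ring. The lactone goes to the lactol, whose carbon is arylated reductively (this opens the helper ring), and the freed CH2OH is esterified.
- Stereochemistry: the enantioselective intramolecular cyclopropanation sets C3 absolutely, and the Z-alkene places the aryl group endo. The cycloaddition inverts that carbon (2,3-trans), and the cis ring fusion fixes 3,4-cis. The Z-alkene of the ester comes with angelic acid.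

Key step: step 6

Assumption: Rh2(5R-MEPY)4, dirhodium tetrakis[methyl (5R)-2-oxopyrrolidine-5-carboxylate], is taken to give the (1S,5R,6S) lactone, by analogy with its sense of induction on other (Z)-allylic diazoacetates. The mirror-image catalyst is equally available should the sense be opposite.

**Step 1**
Reactants: 1 4-iodo-1,2-dimethoxybenzene; 2 prop-2-yn-1-ol
Product: 3 3-(3,4-dimethoxyphenyl)prop-2-yn-1-ol
Conditions: PdCl2(PPh3)2 (2 mol %), CuI (4 mol %), Et3N, THF, rt
Reagents that add atoms: none
Why: Sonogashira coupling of an aryl iodide with a terminal alkyne forms the aryl–C(sp) bond under mild conditions and tolerates the free hydroxyl group.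

**Step 2**
Reactants: 3 3-(3,4-dimethoxyphenyl)prop-2-yn-1-ol
Product: 4 (2Z)-3-(3,4-dimethoxyphenyl)prop-2-en-1-ol
Conditions: H2 (1 atm), Pd/CaCO3 poisoned with Pb(OAc)2, quinoline, EtOAc, rt
Reagents that add atoms: none
Why: Lindlar-type semihydrogenation adds hydrogen syn to the adsorbed alkyne and so gives the Z-alkene, with quinoline holding back over-reduction and Z to E isomerisation.

**Step 3**
Reactants: 4 (2Z)-3-(3,4-dimethoxyphenyl)prop-2-en-1-ol; 5 bromoacetyl bromide
Product: 6 (2Z)-3-(3,4-dimethoxyphenyl)prop-2-en-1-yl bromoacetate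
Conditions: NaHCO3, MeCN, 0 °C
Reagents that add atoms: none
Why: O-acylation of a primary alcohol by an acid bromide, with solid NaHCO3 taking up HBr so that the acid-labile electron-rich allylic system is not ionised.

**Step 4**
Reactants: 6 (2Z)-3-(3,4-dimethoxyphenyl)prop-2-en-1-yl bromoacetate
Product: 7 (2Z)-3-(3,4-dimethoxyphenyl)prop-2-en-1-yl diazoacetate
Conditions: TsNHNHTs, DBU, THF, 0 °C
Reagents that add atoms: N,N'-ditosylhydrazine, Cc1ccc(cc1)S(=O)(=O)NNS(=O)(=O)c1ccc(C)cc1
Why: N-alkylation of ditosylhydrazine by the bromoacetate followed by two base-induced losses of sulfinate (Bamford–Stevens-type elimination) is a standard mild passage from bromoacetates to diazoacetates and leaves the Z-alkene untouched.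

**Step 5**
Reactants: 7 (2Z)-3-(3,4-dimethoxyphenyl)prop-2-en-1-yl diazoacetate
Product: 8 (1S,5R,6S)-6-(3,4-dimethoxyphenyl)-3-oxabicyclo[3.1.0]hexan-2-one (aryl endo; the three cyclopropane hydrogens on one face)
Conditions: Rh2(5R-MEPY)4 (1 mol %), CH2Cl2, reflux, slow addition of 7
Reagents that add atoms: none
Why: Enantioselective intramolecular cyclopropanation by a chiral dirhodium carboxamidate carbene is concerted and syn, so the Z geometry is carried into the endo position of the aryl group, the short tether enforces the cis-fused lactone, and the catalyst selects the alkene face that sets C1, C5 and C6 together.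

**Step 6**
Reactants: 8 (1S,5R,6S)-6-(3,4-dimethoxyphenyl)-3-oxabicyclo[3.1.0]hexan-2-one; 9 formaldehyde
Product: 11 (1R,5R,6S)-6-(3,4-dimethoxyphenyl)-3,7-dioxabicyclo[3.3.0]octan-2-one (cis-fused; aryl exo), via oxocarbenium silyl ketene acetal 10 (not isolated)
Conditions: CH2O gas (from paraformaldehyde at 150 °C, excess) passed into 8, Me3SiOTf (20 mol %), CH2Cl2, −78 to −30 °C; Et3N quench
Reagents that add atoms: trimethylsilyl triflate, C[Si](C)(C)OS(=O)(=O)C(F)(F)F (its atoms stand in 10 only and are released again on ring closure)
Why: Proposed new method: Me3SiOTf silylates the lactone carbonyl oxygen of 8, the oxygen of free formaldehyde attacks the donor carbon C6 from the side opposite to the breaking C1–C6 bond, and the oxocarbenium ion/silyl ketene acetal 10 so formed closes by a Mukaiyama-type attack of C1 on the O=CH2 carbon with return of Me3SiOTf, so that the O–C(aryl) bond and the CH2–C bond of the oxolane arise in one operation. The closest known reaction type is the Lewis-acid-catalysed formal (3+2) cycloaddition of aldehydes with 2-arylcyclopropane-1,1-diesters, together with its Me3SiOTf-promoted variant for oxygen-donor cyclopropanes that bear a single carbonyl acceptor; not yet shown are an aryl donor paired with one lactone acceptor and formaldehyde as partner, which should be made up for by the strong 3,4-dimethoxyphenyl donor, by the strain of the all-cis bicyclo[3.1.0]hexane and by the near-parallel alignment of the C1–C6 bond with the carbonyl pi system. The only ring closed is the oxolane, in a 5-(enolexo)-endo-trig mode at the oxocarbenium carbon, as in the diester series. C6 of 11 (C2 of the target) is set by inversion at the endo-aryl carbon, and a leak through an open benzylic ion pair should end at the same epimer, since allylic 1,3-strain keeps C5–H eclipsed with the aryl group while oxygen enters from the side of C1; C1 of 11 (C4 of the target) is set by the tether, because the electrophile hangs from C5 and reaches only that face of the ketene acetal and a bicyclo[3.3.0]octane has to be cis-fused; C5 is not touched. The step needs cleavage of C1–C6 and not of C1–C5 or C5–C6, which is secured because only C1–C6 joins donor and acceptor carbon, and it needs oxygen-first addition, which the non-nucleophilic triflate secures (a halide would open the ring first and allow an intermolecular aldol on the wrong face). It also needs the veratryl ring to escape hydroxymethylation and 11 to escape benzylic epimerisation, for which the far higher Lewis basicity of the lactone compared with formaldehyde, the low temperature and the amine quench are relied on.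

**Step 7**
Reactants: 11 (1R,5R,6S)-6-(3,4-dimethoxyphenyl)-3,7-dioxabicyclo[3.3.0]octan-2-one
Product: 12 (1R,5R,6S)-6-(3,4-dimethoxyphenyl)-3,7-dioxabicyclo[3.3.0]octan-2-ol (lactol; both anomers)
Conditions: iBu2AlH, CH2Cl2, −78 °C; aq. potassium sodium tartrate
Reagents that add atoms: none
Why: Partial reduction of a gamma-lactone with iBu2AlH stops at the aluminium hemiacetal at low temperature, and the cis-fused lactol rests in its ring form, which shields the alpha stereocentre from epimerisation.

**Step 8**
Reactants: 12 (1R,5R,6S)-6-(3,4-dimethoxyphenyl)-3,7-dioxabicyclo[3.3.0]octan-2-ol; 13 3,4-dimethoxyphenylboronic acid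
Product: 17 [(2S,3R,4R)-4-(3,4-dimethoxybenzyl)-2-(3,4-dimethoxyphenyl)oxolan-3-yl]methanol, via tosylhydrazone 14 (not isolated), via diazoalkane 15 (not isolated), via benzylic boronic acid 16 (not isolated)
Conditions: TsNHNH2, 1,4-dioxane, 80 °C; then 13, K2CO3, 110 °C
Reagents that add atoms: p-toluenesulfonohydrazide, Cc1ccc(cc1)S(=O)(=O)NN (its atoms stand in 14 and 15 only)
Why: Metal-free reductive coupling of a tosylhydrazone with a boronic acid, in which Bamford–Stevens loss of sulfinate gives the diazoalkane, the arylboronic acid carboborates it with 1,2-aryl shift and loss of N2, and protodeboronation leaves the CH2–aryl link without touching the ring stereocentres or the benzylic C2–O bond.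

**Step 9**
Reactants: 17 [(2S,3R,4R)-4-(3,4-dimethoxybenzyl)-2-(3,4-dimethoxyphenyl)oxolan-3-yl]methanol; 18 angelic acid ((2Z)-2-methylbut-2-enoic acid)
Product: 19 leoligin, [(2S,3R,4R)-4-(3,4-dimethoxybenzyl)-2-(3,4-dimethoxyphenyl)oxolan-3-yl]methyl (2Z)-2-methylbut-2-enoate
Conditions: PPh3, DIAD, THF, 0 °C to rt
Reagents that add atoms: none
Why: Mitsunobu esterification activates the primary alcohol and uses angelic acid only as carboxylate nucleophile, so the acid is never turned into an acyl electrophile, its Z-alkene should not isomerise, and no ring stereocentre takes part.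

**Compound list**
1 | 4-iodo-1,2-dimethoxybenzene | COc1ccc(I)cc1OC | starting material
2 | prop-2-yn-1-ol | C#CCO | starting material
3 | 3-(3,4-dimethoxyphenyl)prop-2-yn-1-ol | OCC#Cc1ccc(OC)c(OC)c1 | intermediate
4 | (2Z)-3-(3,4-dimethoxyphenyl)prop-2-en-1-ol | OC/C=C\c1ccc(OC)c(OC)c1 | intermediate
5 | bromoacetyl bromide | BrCC(Br)=O | starting material
6 | (2Z)-3-(3,4-dimethoxyphenyl)prop-2-en-1-yl bromoacetate | BrCC(=O)OC/C=C\c1ccc(OC)c(OC)c1 | intermediate
7 | (2Z)-3-(3,4-dimethoxyphenyl)prop-2-en-1-yl diazoacetate | [N-]=[N+]=CC(=O)OC/C=C\c1ccc(OC)c(OC)c1 | intermediate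
8 | (1S,5R,6S)-6-(3,4-dimethoxyphenyl)-3-oxabicyclo[3.1.0]hexan-2-one (aryl endo) | O=C1OC[C@@H]2[C@H](c3ccc(OC)c(OC)c3)[C@H]12 | intermediate
9 | formaldehyde (monomer, set free from commercial paraformaldehyde) | C=O | starting material
10 | {(S)-(3,4-dimethoxyphenyl)[(3R)-5-(trimethylsilyloxy)-2,3-dihydrofuran-3-yl]methyl}(methylidene)oxonium triflate | C=[O+][C@H](c1ccc(OC)c(OC)c1)[C@H]1COC(O[Si](C)(C)C)=C1.[O-]S(=O)(=O)C(F)(F)F | intermediate
11 | (1R,5R,6S)-6-(3,4-dimethoxyphenyl)-3,7-dioxabicyclo[3.3.0]octan-2-one (cis-fused, aryl exo) | O=C1OC[C@@H]2[C@@H](c3ccc(OC)c(OC)c3)OC[C@H]12 | intermediate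
12 | (1R,5R,6S)-6-(3,4-dimethoxyphenyl)-3,7-dioxabicyclo[3.3.0]octan-2-ol (both anomers) | OC1OC[C@@H]2[C@@H](c3ccc(OC)c(OC)c3)OC[C@H]12 | intermediate
13 | 3,4-dimethoxyphenylboronic acid | OB(O)c1ccc(OC)c(OC)c1 | starting material
14 | N'-[(E)-{(3S,4R,5S)-5-(3,4-dimethoxyphenyl)-4-(hydroxymethyl)oxolan-3-yl}methylidene]-4-methylbenzenesulfonohydrazide | OC[C@H]1[C@@H](/C=N/NS(=O)(=O)c2ccc(C)cc2)CO[C@@H]1c1ccc(OC)c(OC)c1 | intermediate
15 | [(2S,3R,4S)-4-(diazomethyl)-2-(3,4-dimethoxyphenyl)oxolan-3-yl]methanol | OC[C@H]1[C@@H](C=[N+]=[N-])CO[C@@H]1c1ccc(OC)c(OC)c1 | intermediate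
16 | {(3,4-dimethoxyphenyl)[(3R,4R,5S)-5-(3,4-dimethoxyphenyl)-4-(hydroxymethyl)oxolan-3-yl]methyl}boronic acid (both epimers at the boron-bearing carbon) | OC[C@H]1[C@@H](C(B(O)O)c2ccc(OC)c(OC)c2)CO[C@@H]1c1ccc(OC)c(OC)c1 | intermediate
17 | [(2S,3R,4R)-4-(3,4-dimethoxybenzyl)-2-(3,4-dimethoxyphenyl)oxolan-3-yl]methanol (lariciresinol dimethyl ether) | OC[C@H]1[C@@H](Cc2ccc(OC)c(OC)c2)CO[C@@H]1c1ccc(OC)c(OC)c1 | intermediate
18 | angelic acid, (2Z)-2-methylbut-2-enoic acid | C/C=C(/C)C(=O)O | starting material
19 | leoligin | C/C=C(/C)C(=O)OC[C@H]1[C@@H](Cc2ccc(OC)c(OC)c2)CO[C@@H]1c1ccc(OC)c(OC)c1 | target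

Total step count: 9. Longest linear sequence: 9 steps (1 to 19).

**Steps most likely to fail**

**Step 6.**
- What may go wrong:
  - A single lactone acceptor may activate the cyclopropane too weakly.
  - The opened ion pair may lose a proton and isomerise to an arylmethylidene lactone.
  - Formaldehyde may polymerise or attack the veratryl ring.
  - Configuration may leak at the benzylic carbon.
- The fallback keeps the same event but uses the classical geminal activation. It sets out from 4 and comes back at 11.
- Acylation of 4 with methyl malonyl chloride (pyridine, CH2Cl2) would give the allyl methyl malonate F1. Diazo transfer (4-acetamidobenzenesulfonyl azide, Et3N, MeCN) would then give the diazomalonate F2.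
- Intramolecular cyclopropanation (Cu(MeCN)4PF6 and a chiral bis(oxazoline) ligand of the matching hand, CH2Cl2) would give the endo-aryl cyclopropane lactone ester F3. This would be enriched by recrystallisation, because carbene transfer from diazomalonates is less face-selective.
- With two geminal acceptors, the reaction with formaldehyde belongs to the well-known aldehyde/cyclopropane-1,1-dicarboxylate (3+2) class (Sn(OTf)2, CH2Cl2). It would give the bicyclic lactone ester F4 with inversion at the aryl-bearing carbon.
- Krapcho demethoxycarbonylation (LiCl, wet DMSO, heat) then removes the helper ester. Protonation is forced to the cis-fused frame of 11.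

**Step 8.**
- What may go wrong:
  - The lactol may open only slowly to the hydrazone.
  - The carbon next to the hydrazone may epimerise.
  - The diazoalkane may undergo a 1,2-hydrogen shift or be captured by the neighbouring hydroxymethyl group.
  - Protodeboronation may be slow.
- The fallback makes the C–C bond by carbonyl addition and removes the oxygen afterwards. It sets out from 12 and comes back at 17.
- 3,4-Dimethoxyphenylmagnesium bromide (THF, 0 °C) would add to the open form of 12 to give the benzylic alcohol diol F5.
- Selective acetylation of the primary hydroxyl group (Ac2O, pyridine, 0 °C) would give the monoacetate F6, which can no longer close to a furofuran.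
- Ionic deoxygenation of the free, easily ionised benzylic alcohol (Et3SiH, BF3·OEt2, CH2Cl2, −78 °C) would give the deoxygenated acetate F7.
- Methanolysis (K2CO3, MeOH) would return 17.

**Step 9.**
- What may go wrong:
  - Displacement at the beta-branched alkoxyphosphonium ion may be slow.
  - The reduced azodicarboxylate may be alkylated.
  - The angelate may isomerise from Z to E during a long reaction.
- The fallback changes from activating the alcohol to acyl transfer without a nucleophilic catalyst (Yamaguchi-type esterification). It sets out from 17 and 18 and comes back at 19.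
- Acid 18 with 2,4,6-trichlorobenzoyl chloride and Et3N (toluene) would give the angelic trichlorobenzoic mixed anhydride F8. Warming F8 with 17 in toluene would acylate the alcohol at the less hindered angeloyl carbonyl group.

**Further compounds**
F1 | step 6 | (2Z)-3-(3,4-dimethoxyphenyl)prop-2-en-1-yl methyl malonate | COC(=O)CC(=O)OC/C=C\c1ccc(OC)c(OC)c1
F2 | step 6 | (2Z)-3-(3,4-dimethoxyphenyl)prop-2-en-1-yl methyl diazomalonate | COC(=O)C(=[N+]=[N-])C(=O)OC/C=C\c1ccc(OC)c(OC)c1
F3 | step 6 | methyl (1S,5R,6R)-6-(3,4-dimethoxyphenyl)-2-oxo-3-oxabicyclo[3.1.0]hexane-1-carboxylate (aryl endo) | O=C1OC[C@@H]2[C@H](c3ccc(OC)c(OC)c3)[C@]12C(=O)OC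
F4 | step 6 | methyl (1R,5R,6S)-6-(3,4-dimethoxyphenyl)-2-oxo-3,7-dioxabicyclo[3.3.0]octane-1-carboxylate (aryl exo) | O=C1OC[C@@H]2[C@@H](c3ccc(OC)c(OC)c3)OC[C@]12C(=O)OC
F5 | step 8 | (3,4-dimethoxyphenyl)[(3R,4R,5S)-5-(3,4-dimethoxyphenyl)-4-(hydroxymethyl)oxolan-3-yl]methanol (both carbinol epimers) | OC[C@H]1[C@@H](C(O)c2ccc(OC)c(OC)c2)CO[C@@H]1c1ccc(OC)c(OC)c1
F6 | step 8 | primary monoacetate of F5 | CC(=O)OC[C@H]1[C@@H](C(O)c2ccc(OC)c(OC)c2)CO[C@@H]1c1ccc(OC)c(OC)c1
F7 | step 8 | [(2S,3R,4R)-4-(3,4-dimethoxybenzyl)-2-(3,4-dimethoxyphenyl)oxolan-3-yl]methyl acetate | CC(=O)OC[C@H]1[C@@H](Cc2ccc(OC)c(OC)c2)CO[C@@H]1c1ccc(OC)c(OC)c1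
F8 | step 9 | (2Z)-2-methylbut-2-enoic 2,4,6-trichlorobenzoic anhydride | C/C=C(/C)C(=O)OC(=O)c1c(Cl)cc(Cl)cc1Cl
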